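**Plan**

- Retrosynthesis: the three silicon protecting groups come off last; the pyran O2–C3 bond is cut back to an alkynyl aldehyde; the C4a–C8a and C7–C8 bonds are then cut together, after the C7 hydroxyl is re-closed onto C4a as an oxygen bridge, by a retro-Diels–Alder reaction to a 3-silyloxyfuran and an (E)-3-aroyloxyacrolein.
- Enabling feature: the carbocycle C4a–C5–C6–C7–C8–C8a of the 7,8-dihydro-6H-isochromen-6-one is a 4-hydroxycyclohex-2-enone (C6 ketone, C4a=C5, tertiary OH at C7), i.e. the ring-opened form of a 7-oxabicyclo[2.2.1]heptene. The furan oxygen becomes the C7 hydroxyl, the furan C3–OSi becomes the C6 ketone, and furan C2 and C5 become C7 and C4a. The enal β- and α-carbons become C8 (carrying the orsellinate oxygen) and C8a (carrying C1 as CHO).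
- Forward order: diynone, then 5-alkynyl-3(2H)-furanone, then the side chain by Sonogashira coupling, then the silyloxyfuran; orsellinic acid is taken to the aroyloxyacrolein. Cycloaddition with bridge opening builds the carbocycle first, a gold cycloisomerisation closes the pyran second, and one desilylation finishes.
- Stereochemistry: the cis C7–O/C8–O relationship comes from the E-dienophile and the endo rule (aroyloxy exo, on the side of the bridge oxygen). The absolute configuration comes from a chiral oxazaborolidinium catalyst. The lactate centre of the starting material is erased at the furan stage.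

Key step: step 8

Assumption: with the (E)-3-aroyloxyacrolein the (R)-configured oxazaborolidinium ion is taken to follow the usual formyl C–H···O binding model of enals and to expose the Si face of the enal β-carbon; if the opposite sense is found, the (S)-configured catalyst is used.

**Route**

Step 1
Reactants: 1 1,4-bis(trimethylsilyl)buta-1,3-diyne; 2 (S)-2-acetoxypropanoyl chloride
Product: 3 (S)-3-oxo-7-(trimethylsilyl)hepta-4,6-diyn-2-yl acetate
Conditions: AlCl3 (1.1 equiv), CH2Cl2, 0 °C; cold dilute HCl work-up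
Reagents that add atoms: none
Why: Friedel–Crafts-type ipso-acylation of an alkynylsilane (the acylium ion attacks the silylated alkyne carbon and the β-silyl vinyl cation loses Me3SiCl) should stop after one acylation because the ynone deactivates the second alkynylsilane, and the lactate centre (commercial S form, the racemate would serve equally) is erased in step 5.

Step 2
Reactants: 3 (S)-3-oxo-7-(trimethylsilyl)hepta-4,6-diyn-2-yl acetate
Product: 4 5-ethynyl-2-methylfuran-3(2H)-one (racemic)
Conditions: K2CO3 (0.2 equiv), MeOH, 0 °C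
Reagents that add atoms: none
Why: Methanolysis should remove the acetate and the alkynyl silyl group, and the freed α'-hydroxyl should add to the ynone β-carbon in a 5-endo-dig oxa-Michael closure, the standard route from α'-hydroxy ynones to 3(2H)-furanones.

Step 3
Reactants: 5 (E)-3-iodoacrylic acid
Product: 6 2-(trimethylsilyl)ethyl (E)-3-iodoacrylate
Conditions: 2-(trimethylsilyl)ethanol, N,N'-dicyclohexylcarbodiimide, 4-(dimethylamino)pyridine (cat.), CH2Cl2, 0 °C
Reagents that add atoms: 2-(trimethylsilyl)ethanol C[Si](C)(C)CCO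
Why: Steglich esterification under mild conditions should keep the E-iodoalkene intact and install an ester that fluoride removes at the end.

Step 4
Reactants: 4 5-ethynyl-2-methylfuran-3(2H)-one; 6 2-(trimethylsilyl)ethyl (E)-3-iodoacrylate
Product: 7 2-(trimethylsilyl)ethyl (E)-5-(5-methyl-4-oxo-4,5-dihydrofuran-2-yl)pent-2-en-4-ynoate (racemic)
Conditions: PdCl2(PPh3)2 (3 mol %), CuI (6 mol %), Et3N, THF, degassed, 0 to 23 °C
Reagents that add atoms: none
Why: Sonogashira coupling of a terminal alkyne with an E-vinyl iodide should proceed with retention of alkene geometry, and the coupling is done on the furanone because it is a far poorer diene than the later silyloxyfuran.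

Step 5
Reactants: 7 2-(trimethylsilyl)ethyl (E)-5-(5-methyl-4-oxo-4,5-dihydrofuran-2-yl)pent-2-en-4-ynoate
Product: 8 2-(trimethylsilyl)ethyl (E)-5-[4-(tert-butyldimethylsilyloxy)-5-methylfuran-2-yl]pent-2-en-4-ynoate
Conditions: TBSOTf (1.2 equiv), Et3N (2 equiv), CH2Cl2, 0 °C; filtration through basic alumina, used at once
Reagents that add atoms: tert-butyldimethylsilyl trifluoromethanesulfonate CC(C)(C)[Si](C)(C)OS(=O)(=O)C(F)(F)F
Why: Silyl enol ether formation at the furanone oxygen is driven by aromatisation to the furan and should give a 3-silyloxyfuran, a cyclic 1-alkoxy-3-silyloxy diene in which the former lactate carbon is sp2.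

Step 6
Reactants: 9 orsellinic acid (2,4-dihydroxy-6-methylbenzoic acid)
Product: 11 2,4-bis(tert-butyldimethylsilyloxy)-6-methylbenzoic acid, via tris-silylated silyl ester 10 (not isolated)
Conditions: TBSCl (3.5 equiv), imidazole, N,N-dimethylformamide, 40 °C; then AcOH/THF/H2O, 23 °C
Reagents that add atoms: tert-butyldimethylsilyl chloride CC(C)(C)[Si](C)(C)Cl
Why: Exhaustive silylation followed by selective hydrolysis of the silyl ester, which is far more labile to mild aqueous acid than the aryl silyl ethers, should give the protected acid.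

Step 7
Reactants: 11 2,4-bis(tert-butyldimethylsilyloxy)-6-methylbenzoic acid; 12 tetrabutylammonium (E)-3-oxoprop-1-en-1-olate (malondialdehyde tetrabutylammonium salt)
Product: 14 (E)-3-oxoprop-1-en-1-yl 2,4-bis(tert-butyldimethylsilyloxy)-6-methylbenzoate, via aroyl chloride 13 (not isolated)
Conditions: (COCl)2 (1.2 equiv), N,N-dimethylformamide (cat.), CH2Cl2, 0 to 23 °C, evaporation; then 12, CH2Cl2, −20 °C
Reagents that add atoms: none
Why: Acid chloride formation and O-acylation of the ambident malondialdehyde enolate at oxygen, as in the known preparation of 3-benzoyloxyacrolein, should give the E-configured enol ester that carries C8 with its ester oxygen, C8a and C1.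

Step 8
Reactants: 8 2-(trimethylsilyl)ethyl (E)-5-[4-(tert-butyldimethylsilyloxy)-5-methylfuran-2-yl]pent-2-en-4-ynoate; 14 (E)-3-oxoprop-1-en-1-yl 2,4-bis(tert-butyldimethylsilyloxy)-6-methylbenzoate
Product: 16 (1R,2S,6R)-2-formyl-6-hydroxy-6-methyl-5-oxo-3-[(3E)-5-oxo-5-[2-(trimethylsilyl)ethoxy]pent-3-en-1-yn-1-yl]cyclohex-3-en-1-yl 2,4-bis(tert-butyldimethylsilyloxy)-6-methylbenzoate, via oxanorbornene adduct 15 (not isolated)
Conditions: (R)-3,3-diphenyl-1-(o-tolyl)tetrahydro-1H,3H-pyrrolo[1,2-c][1,3,2]oxazaborole (20 mol %), HN(SO2CF3)2 (18 mol %), CH2Cl2, −78 °C; then CF3CO2H (0.5 equiv), H2O (5 equiv), THF, −78 to 0 °C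
Reagents that add atoms: none
Why: The oxazaborolidinium ion binds the formyl oxygen of 14, and the 3-silyloxyfuran 8 adds in an asynchronous concerted [4+2] cycloaddition in which the bond from the methyl-bearing furan carbon (future C7) to the acyloxy-bearing enal β-carbon (future C8) leads and the bond from the alkynyl-bearing furan carbon (future C4a) to the enal α-carbon (future C8a) follows; the closest known reaction type is the chiral-boron-catalysed Diels–Alder reaction of furans and of 1-alkoxy-3-silyloxy dienes with enals. The carbocycle is closed by this intermolecular suprafacial [4+2] addition as a 7-oxabicyclo[2.2.1]heptene, and on acidification the silyl enol ether expels the bridging C4a–O bond, as the alkoxy group is lost from a 1-alkoxy-3-silyloxy diene adduct, which unveils the C6 ketone, the C4a=C5 double bond and the tertiary C7 hydroxyl. The relative configuration of C7 and C8 follows from the E geometry of 14 and the endo position of the catalyst-bound formyl group, which places the aroyloxy group exo, on the side of the oxygen bridge and therefore cis to the C7 oxygen. The absolute configuration of both centres is set by the catalyst, which shields one face of the s-trans enal so that the furan adds to the Si face of the β-carbon; the centres at C4a and C8a are transient. The step needs regioselectivity, secured by the 3-silyloxy group (the nucleophilic furan C2 meets the electrophilic enal β-carbon), chemoselectivity for the Lewis-acid-bound enal over the enynoate of 8, and survival of the β-aroyloxy aldehyde, secured by low temperature and an acidic instead of a basic work-up.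

Step 9
Reactants: 16 the enone aldehyde from step 8
Product: 17 (7R,8R)-7-hydroxy-7-methyl-6-oxo-3-[(E)-3-oxo-3-[2-(trimethylsilyl)ethoxy]prop-1-en-1-yl]-7,8-dihydro-6H-isochromen-8-yl 2,4-bis(tert-butyldimethylsilyloxy)-6-methylbenzoate
Conditions: Ph3PAuN(SO2CF3)2 (5 mol %), CH2Cl2, 23 °C
Reagents that add atoms: none
Why: Cationic monovalent gold should activate the alkyne for 6-endo-dig attack by the formyl (enol) oxygen, and loss of the C8a proton with protodeauration gives the pyran with C1=C8a and C3=C4, the known cycloisomerisation of o-alkynyl aldehydes used for azaphilones, under neutral conditions that leave the C8 ester and the C7 and C8 centres untouched.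

Step 10
Reactants: 17 the protected azaphilone from step 9
Product: 18 (7R,8R)-3-[(E)-2-carboxyethenyl]-7-hydroxy-7-methyl-6-oxo-7,8-dihydro-6H-isochromen-8-yl 2,4-dihydroxy-6-methylbenzoate
Conditions: Bu4NF (4 equiv), AcOH (4 equiv), THF, 0 to 23 °C
Reagents that add atoms: none
Why: Fluoride-mediated desilylation should cleave both aryl silyl ethers and fragment the 2-(trimethylsilyl)ethyl ester with loss of ethene, while the acetic acid buffer keeps the medium from becoming basic enough for acyl shift or retro-aldol cleavage.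

**Compound list**

1 | 1,4-bis(trimethylsilyl)buta-1,3-diyne | C[Si](C)(C)C#CC#C[Si](C)(C)C | starting material
2 | (S)-2-acetoxypropanoyl chloride | C[C@H](OC(C)=O)C(Cl)=O | starting material
3 | (S)-3-oxo-7-(trimethylsilyl)hepta-4,6-diyn-2-yl acetate | C[C@H](OC(C)=O)C(=O)C#CC#C[Si](C)(C)C | intermediate
4 | 5-ethynyl-2-methylfuran-3(2H)-one (racemic) | CC1OC(C#C)=CC1=O | intermediate
5 | (E)-3-iodoacrylic acid | OC(=O)/C=C/I | starting material
6 | 2-(trimethylsilyl)ethyl (E)-3-iodoacrylate | I/C=C/C(=O)OCC[Si](C)(C)C | intermediate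
7 | 2-(trimethylsilyl)ethyl (E)-5-(5-methyl-4-oxo-4,5-dihydrofuran-2-yl)pent-2-en-4-ynoate (racemic) | CC1OC(C#C/C=C/C(=O)OCC[Si](C)(C)C)=CC1=O | intermediate
8 | 2-(trimethylsilyl)ethyl (E)-5-[4-(tert-butyldimethylsilyloxy)-5-methylfuran-2-yl]pent-2-en-4-ynoate | Cc1oc(C#C/C=C/C(=O)OCC[Si](C)(C)C)cc1O[Si](C)(C)C(C)(C)C | intermediate
9 | orsellinic acid (2,4-dihydroxy-6-methylbenzoic acid) | Cc1cc(O)cc(O)c1C(=O)O | starting material
10 | tert-butyldimethylsilyl 2,4-bis(tert-butyldimethylsilyloxy)-6-methylbenzoate | Cc1cc(O[Si](C)(C)C(C)(C)C)cc(O[Si](C)(C)C(C)(C)C)c1C(=O)O[Si](C)(C)C(C)(C)C | intermediate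
11 | 2,4-bis(tert-butyldimethylsilyloxy)-6-methylbenzoic acid | Cc1cc(O[Si](C)(C)C(C)(C)C)cc(O[Si](C)(C)C(C)(C)C)c1C(=O)O | intermediate
12 | tetrabutylammonium (E)-3-oxoprop-1-en-1-olate | [O-]/C=C/C=O.CCCC[N+](CCCC)(CCCC)CCCC | starting material
13 | 2,4-bis(tert-butyldimethylsilyloxy)-6-methylbenzoyl chloride | Cc1cc(O[Si](C)(C)C(C)(C)C)cc(O[Si](C)(C)C(C)(C)C)c1C(Cl)=O | intermediate
14 | (E)-3-oxoprop-1-en-1-yl 2,4-bis(tert-butyldimethylsilyloxy)-6-methylbenzoate | Cc1cc(O[Si](C)(C)C(C)(C)C)cc(O[Si](C)(C)C(C)(C)C)c1C(=O)O/C=C/C=O | intermediate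
15 | (1R,2R,3R,4R)-6-(tert-butyldimethylsilyloxy)-3-formyl-1-methyl-4-[(3E)-5-oxo-5-[2-(trimethylsilyl)ethoxy]pent-3-en-1-yn-1-yl]-7-oxabicyclo[2.2.1]hept-5-en-2-yl 2,4-bis(tert-butyldimethylsilyloxy)-6-methylbenzoate (aroyloxy exo, formyl endo) | C[C@]12O[C@](C#C/C=C/C(=O)OCC[Si](C)(C)C)(C=C1O[Si](C)(C)C(C)(C)C)[C@H](C=O)[C@H]2OC(=O)c1c(C)cc(O[Si](C)(C)C(C)(C)C)cc1O[Si](C)(C)C(C)(C)C | intermediate
16 | (1R,2S,6R)-2-formyl-6-hydroxy-6-methyl-5-oxo-3-[(3E)-5-oxo-5-[2-(trimethylsilyl)ethoxy]pent-3-en-1-yn-1-yl]cyclohex-3-en-1-yl 2,4-bis(tert-butyldimethylsilyloxy)-6-methylbenzoate (hydroxyl and aroyloxy cis) | O=C[C@H]1C(C#C/C=C/C(=O)OCC[Si](C)(C)C)=CC(=O)[C@](C)(O)[C@@H]1OC(=O)c1c(C)cc(O[Si](C)(C)C(C)(C)C)cc1O[Si](C)(C)C(C)(C)C | intermediate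
17 | (7R,8R)-7-hydroxy-7-methyl-6-oxo-3-[(E)-3-oxo-3-[2-(trimethylsilyl)ethoxy]prop-1-en-1-yl]-7,8-dihydro-6H-isochromen-8-yl 2,4-bis(tert-butyldimethylsilyloxy)-6-methylbenzoate | Cc1cc(O[Si](C)(C)C(C)(C)C)cc(O[Si](C)(C)C(C)(C)C)c1C(=O)O[C@@H]1C2=COC(/C=C/C(=O)OCC[Si](C)(C)C)=CC2=CC(=O)[C@]1(C)O | intermediate
18 | (7R,8R)-3-[(E)-2-carboxyethenyl]-7-hydroxy-7-methyl-6-oxo-7,8-dihydro-6H-isochromen-8-yl 2,4-dihydroxy-6-methylbenzoate | Cc1cc(O)cc(O)c1C(=O)O[C@@H]1C2=COC(/C=C/C(=O)O)=CC2=CC(=O)[C@]1(C)O | target

**Count and risks**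

Total step count: 10. Longest linear sequence: 7 steps (steps 1, 2, 4, 5, 8, 9, 10).

Steps most likely to fail:

Step 8. The cycloaddition may discriminate poorly between the two faces of the enal and between endo and exo approach, because the catalyst-bound formyl group has to sit under a furan that is substituted at both termini. The fallback sets out from 8 and 14 and comes back at 17; it gives up reagent control in favour of resolution. The cycloaddition is run with a catalytic amount of the achiral Lewis acid B(C6F5)3 in CH2Cl2 at −78 °C to give the racemic oxanorbornene adduct F1, which is opened in the same flask with CF3CO2H and water to the racemic enone aldehyde F2. The exo-derived C8 epimer is removed at this stage as a diastereomer. F2 is cyclised under the conditions of step 9 to the racemic protected azaphilone F3, and F3 is resolved by preparative chromatography on a cellulose tris(3,5-dimethylphenylcarbamate) stationary phase; the (7R,8R) enantiomer is 17.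

Step 9. The formyl oxygen may attack the proximal alkyne carbon (5-exo-dig closure to an alkylidene furan), or the cationic gold species may ionise the allylic C8 ester. The fallback sets out from 16 and comes back at 17; it replaces π-acid catalysis by a stoichiometric electrophile-driven closure. N-iodosuccinimide in CH2Cl2 at 0 °C should form the iodonium ion of the alkyne and trigger 6-endo attack of the formyl oxygen to give the 4-iodopyran F4. Radical hydrodeiodination of F4 with (Me3Si)3SiH and Et3B/air in toluene at 0 °C returns 17.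

Step 10. Removing three silicon groups at once with fluoride may degrade the product by acyl shift from the C8 to the C7 oxygen, by retro-aldol cleavage or by nucleophilic opening of the pyran. The fallback sets out from 17 and comes back at 18; it uses two orthogonal, non-basic operations. KHF2 in MeOH at 23 °C should remove only the two aryl silyl ethers and give the diphenol 2-(trimethylsilyl)ethyl ester F5. CF3CO2H in CH2Cl2 at 0 °C then cleaves the 2-(trimethylsilyl)ethyl ester of F5 by acidolysis to 18.

Further compounds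
F1 | step 8 | racemic oxanorbornene adduct (15 and its enantiomer, not isolated) | C[C@]12O[C@](C#C/C=C/C(=O)OCC[Si](C)(C)C)(C=C1O[Si](C)(C)C(C)(C)C)[C@H](C=O)[C@H]2OC(=O)c1c(C)cc(O[Si](C)(C)C(C)(C)C)cc1O[Si](C)(C)C(C)(C)C.C[C@@]12O[C@@](C#C/C=C/C(=O)OCC[Si](C)(C)C)(C=C1O[Si](C)(C)C(C)(C)C)[C@@H](C=O)[C@@H]2OC(=O)c1c(C)cc(O[Si](C)(C)C(C)(C)C)cc1O[Si](C)(C)C(C)(C)C
F2 | step 8 | racemic enone aldehyde (16 and its enantiomer) | O=C[C@H]1C(C#C/C=C/C(=O)OCC[Si](C)(C)C)=CC(=O)[C@](C)(O)[C@@H]1OC(=O)c1c(C)cc(O[Si](C)(C)C(C)(C)C)cc1O[Si](C)(C)C(C)(C)C.O=C[C@@H]1C(C#C/C=C/C(=O)OCC[Si](C)(C)C)=CC(=O)[C@@](C)(O)[C@H]1OC(=O)c1c(C)cc(O[Si](C)(C)C(C)(C)C)cc1O[Si](C)(C)C(C)(C)C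
F3 | step 8 | racemic protected azaphilone (17 and its enantiomer) | Cc1cc(O[Si](C)(C)C(C)(C)C)cc(O[Si](C)(C)C(C)(C)C)c1C(=O)O[C@@H]1C2=COC(/C=C/C(=O)OCC[Si](C)(C)C)=CC2=CC(=O)[C@]1(C)O.Cc1cc(O[Si](C)(C)C(C)(C)C)cc(O[Si](C)(C)C(C)(C)C)c1C(=O)O[C@H]1C2=COC(/C=C/C(=O)OCC[Si](C)(C)C)=CC2=CC(=O)[C@@]1(C)O
F4 | step 9 | (7R,8R)-7-hydroxy-4-iodo-7-methyl-6-oxo-3-[(E)-3-oxo-3-[2-(trimethylsilyl)ethoxy]prop-1-en-1-yl]-7,8-dihydro-6H-isochromen-8-yl 2,4-bis(tert-butyldimethylsilyloxy)-6-methylbenzoate | Cc1cc(O[Si](C)(C)C(C)(C)C)cc(O[Si](C)(C)C(C)(C)C)c1C(=O)O[C@@H]1C2=COC(/C=C/C(=O)OCC[Si](C)(C)C)=C(I)C2=CC(=O)[C@]1(C)O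
F5 | step 10 | (7R,8R)-7-hydroxy-7-methyl-6-oxo-3-[(E)-3-oxo-3-[2-(trimethylsilyl)ethoxy]prop-1-en-1-yl]-7,8-dihydro-6H-isochromen-8-yl 2,4-dihydroxy-6-methylbenzoate | Cc1cc(O)cc(O)c1C(=O)O[C@@H]1C2=COC(/C=C/C(=O)OCC[Si](C)(C)C)=CC2=CC(=O)[C@]1(C)O
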